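**Retrosynthetic overview**

Numbering: ring carbons C1–C10 (C1–C3 CH2, C4 C(OH)CH3, C5 CH–O-acyl, C6 lactone CH–O, C7 ring-fusion CH, C8 CHOH, C9 C=O, C10 CHCH3); lactone carbons C11 (bearing C13H2=) and C12 (C=O).
The strategy rests on the two neighbouring oxygen-bearing ring carbons C5 and C6: O6 reaches the C12 carboxyl through a five-membered ring, O5 only through a six-membered one. The ten-membered carbocycle is therefore cut at C5–C6 (to a 5,6-dialdehyde) and the γ-lactone at O6–C12 (to a methyl ester); one reductive step closes the carbocycle first and the lactone second.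
The open-chain dialdehyde comes from an Evans syn-aldol (C7–C8) between a succinate imide (C6, C7, C11, C12) and an α-silyloxy aldehyde holding C8–C10 and C1–C5 of (S)-citronellal intact. C9–O is set by proline α-aminoxylation, C4–O by Sharpless epoxidation and hydride opening, C5–O by allylic oxidation of the E-methyl group.
After ring closure: methylenation at C11, acylation of O5 with (R)-2-methylbutanoic acid, oxidation of C9–OH to the ketone, desilylation.

Key step: step 18

Remarks on the chemistry: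
- C9 is a carbinol only until step 22; it is set as 9R (8,9-anti) because this epimer comes from L-proline and is the matched partner of the aldol in step 12.
- O4 is carried as a triethylsilyl ether, not an acetal: a chelate-controlled approach past the C4 methyl would lead to the 5-epimer, whereas a non-chelating silyl ether favours the polar Felkin–Anh arrangement that leads to 5S; it is also removed by fluoride at the end.
- From compound 15 on, the locants C1–C13 defined above are used in the names.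

**Route**

Step 1
Reactants: 1 (S)-citronellal
Product: 3 (2R,3S)-3,7-dimethyl-2-[(phenylamino)oxy]oct-6-en-1-ol, via alpha-anilinooxy aldehyde 2 (not isolated)
Conditions: PhNO, L-proline (20 mol%), DMSO, rt; then NaBH4, EtOH, 0 °C
Reagents that add atoms: nitrosobenzene O=Nc1ccccc1
Why: Proline-enamine α-aminoxylation, in which the anti-enamine of L-proline takes the nitroso oxygen on the face directed by the carboxylic acid, should set C9 as R under catalyst control over the C10 methyl, and borohydride reduction in the same flask secures the labile aldehyde.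

Step 2
Reactants: 3 (2R,3S)-3,7-dimethyl-2-[(phenylamino)oxy]oct-6-en-1-ol
Product: 4 (2R,3S)-3,7-dimethyloct-6-ene-1,2-diol
Conditions: Zn dust, AcOH, THF/H2O, rt
Reagents that add atoms: none
Why: Reductive cleavage of the weak N–O bond by zinc in acetic acid should free the C9 hydroxyl without touching the alkene or either stereocentre.

Step 3
Reactants: 4 (2R,3S)-3,7-dimethyloct-6-ene-1,2-diol
Product: 5 (4R)-2,2-dimethyl-4-[(2S)-6-methylhept-5-en-2-yl]-1,3-dioxolane
Conditions: Me2C(OMe)2, PPTS (cat.), CH2Cl2, rt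
Reagents that add atoms: 2,2-dimethoxypropane COC(C)(C)OC
Why: Acid-catalysed isopropylidene acetal formation ties the 1,2-diol into one group that tolerates the oxidation, base and hydride steps that follow.

Step 4
Reactants: 5 (4R)-2,2-dimethyl-4-[(2S)-6-methylhept-5-en-2-yl]-1,3-dioxolane
Product: 6 (2E,6S)-6-[(4R)-2,2-dimethyl-1,3-dioxolan-4-yl]-2-methylhept-2-en-1-ol
Conditions: SeO2 (0.3 equiv), t-BuOOH, salicylic acid (cat.), CH2Cl2, rt, stopped before over-oxidation
Reagents that add atoms: tert-butyl hydroperoxide CC(C)(C)OO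
Why: Riley allylic oxidation (ene reaction, then [2,3]-sigmatropic shift of the allylseleninic acid) is known to take the E-methyl group of a trisubstituted gem-dimethyl alkene, which places the C5 hydroxyl and gives the E allylic alcohol.

Step 5
Reactants: 6 (2E,6S)-6-[(4R)-2,2-dimethyl-1,3-dioxolan-4-yl]-2-methylhept-2-en-1-ol
Product: 7 [(2S,3S)-3-{(3S)-3-[(4R)-2,2-dimethyl-1,3-dioxolan-4-yl]butyl}-2-methyloxiran-2-yl]methanol
Conditions: Ti(OiPr)4 (cat.), L-(+)-diethyl tartrate (cat.), t-BuOOH, 4 Å MS, CH2Cl2, −20 °C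
Reagents that add atoms: tert-butyl hydroperoxide CC(C)(C)OO
Why: Sharpless asymmetric epoxidation with L-(+)-tartrate delivers oxygen to the face of an E-2-methyl allylic alcohol that gives the (2S,3S)-epoxy alcohol, so C4 receives its oxygen with the target configuration under reagent control.

Step 6
Reactants: 7 [(2S,3S)-3-{(3S)-3-[(4R)-2,2-dimethyl-1,3-dioxolan-4-yl]butyl}-2-methyloxiran-2-yl]methanol
Product: 8 (4R)-4-[(2S)-4-{(2S,3S)-3-[(4-methoxybenzyl)oxymethyl]-3-methyloxiran-2-yl}butan-2-yl]-2,2-dimethyl-1,3-dioxolane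
Conditions: NaH, PMBCl, Bu4NI (cat.), THF, 0 °C → rt
Reagents that add atoms: 4-methoxybenzyl chloride COc1ccc(CCl)cc1
Why: Williamson etherification of the primary alkoxide gives a PMB ether that can later be removed oxidatively, and protecting before the hydride step means O4 and O5 never have to be differentiated as a diol.

Step 7
Reactants: 8 (4R)-4-[(2S)-4-{(2S,3S)-3-[(4-methoxybenzyl)oxymethyl]-3-methyloxiran-2-yl}butan-2-yl]-2,2-dimethyl-1,3-dioxolane
Product: 9 (2R,6S)-6-[(4R)-2,2-dimethyl-1,3-dioxolan-4-yl]-1-[(4-methoxybenzyl)oxy]-2-methylheptan-2-ol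
Conditions: LiEt3BH, THF, 0 °C → rt; H2O
Reagents that add atoms: none
Why: SN2 hydride opening of the trisubstituted epoxide at its less substituted carbon C3 leaves the C4–O bond untouched, so the tertiary alcohol should form with C4 retained.

Step 8
Reactants: 9 (2R,6S)-6-[(4R)-2,2-dimethyl-1,3-dioxolan-4-yl]-1-[(4-methoxybenzyl)oxy]-2-methylheptan-2-ol
Product: 10 (2R,3S,7R)-8-[(4-methoxybenzyl)oxy]-3,7-dimethyloctane-1,2,7-triol
Conditions: AcOH/H2O (4:1), 40 °C
Reagents that add atoms: none
Why: Acid-catalysed hydrolysis removes the terminal isopropylidene acetal, while the PMB ether and the tertiary alcohol are stable to aqueous acetic acid.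

Step 9
Reactants: 10 (2R,3S,7R)-8-[(4-methoxybenzyl)oxy]-3,7-dimethyloctane-1,2,7-triol
Product: 11 (2R,3S,7R)-8-[(4-methoxybenzyl)oxy]-3,7-dimethyl-1,2,7-tris(triethylsilyloxy)octane
Conditions: TESOTf (3.6 equiv), 2,6-lutidine, CH2Cl2, −78 → 0 °C
Reagents that add atoms: triethylsilyl trifluoromethanesulfonate CC[Si](CC)(CC)OS(=O)(=O)C(F)(F)F
Why: Silylation with a silyl triflate and a hindered pyridine base is fast enough to cap the primary, the secondary and the tertiary hydroxyl in one operation.

Step 10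
Reactants: 11 (2R,3S,7R)-8-[(4-methoxybenzyl)oxy]-3,7-dimethyl-1,2,7-tris(triethylsilyloxy)octane
Product: 12 (2R,3S,7R)-8-[(4-methoxybenzyl)oxy]-3,7-dimethyl-2,7-bis(triethylsilyloxy)octanal
Conditions: (COCl)2, DMSO, CH2Cl2, −78 → −35 °C; Et3N, −78 → 0 °C
Reagents that add atoms: none
Why: Under Swern conditions the chlorosulfonium species cleaves only the unhindered primary triethylsilyl ether and oxidises it in the same flask, giving the C8 aldehyde with O9 still silylated and no separate deprotection.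

Step 11
Reactants: 13 (S)-4-benzyloxazolidin-2-one; 14 methyl 4-chloro-4-oxobutanoate
Product: 15 methyl 4-[(4S)-4-benzyl-2-oxooxazolidin-3-yl]-4-oxobutanoate
Conditions: Et3N, DMAP (cat.), CH2Cl2, 0 °C → rt
Reagents that add atoms: none
Why: DMAP-catalysed N-acylation of the oxazolidinone by the acid chloride of monomethyl succinate gives the imide whose auxiliary controls the aldol.

Step 12
Reactants: 15 methyl 4-[(4S)-4-benzyl-2-oxooxazolidin-3-yl]-4-oxobutanoate; 12 (2R,3S,7R)-8-[(4-methoxybenzyl)oxy]-3,7-dimethyl-2,7-bis(triethylsilyloxy)octanal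
Product: 17 syn-aldol adduct methyl (3S,4S,5R,6S,10R)-3-{[(4S)-4-benzyl-2-oxooxazolidin-3-yl]carbonyl}-4-hydroxy-11-[(4-methoxybenzyl)oxy]-6,10-dimethyl-5,10-bis(triethylsilyloxy)undecanoate, via Z-dibutylboron enolate 16 (not isolated)
Conditions: Bu2BOTf, i-Pr2NEt, CH2Cl2, −78 → 0 °C; 12, −78 → 0 °C; pH 7 buffer, MeOH, H2O2, 0 °C
Reagents that add atoms: none
Why: Evans syn-aldol, in which the Z boron enolate of the imide (the ester is not enolised) reacts through a chair Zimmerman–Traxler transition state on the face left open by the auxiliary benzyl group, should set C7 and C8 as in the target, and the Cornforth/Felkin preference of the α-silyloxy aldehyde for the 8,9-anti adduct is matched with this sense.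

Step 13
Reactants: 17 syn-aldol adduct (8-OH)
Product: 18 O8 tert-butyldimethylsilyl ether of 17
Conditions: TBSOTf, 2,6-lutidine, CH2Cl2, −78 °C, on the crude adduct
Reagents that add atoms: tert-butyldimethylsilyl trifluoromethanesulfonate CC(C)(C)[Si](C)(C)OS(=O)(=O)C(F)(F)F
Why: Low-temperature silylation with the silyl triflate caps the hindered C8 hydroxyl before it can cyclise onto the C12 methyl ester and distinguishes O8 (TBS) from O9 (TES) for the end of the route.

Step 14
Reactants: 18 O8 tert-butyldimethylsilyl ether of 17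
Product: 19 methyl (3S,4S,5R,6S,10R)-4-[tert-butyl(dimethyl)silyl]oxy-3-[(ethylsulfanyl)carbonyl]-11-[(4-methoxybenzyl)oxy]-6,10-dimethyl-5,10-bis(triethylsilyloxy)undecanoate
Conditions: EtSH, n-BuLi, THF, 0 °C
Reagents that add atoms: ethanethiol CCS
Why: Transthioesterification, in which lithium ethanethiolate displaces the oxazolidinone at the activated exocyclic imide carbonyl, gives the thioester and returns the auxiliary, the methyl ester being far less electrophilic.

Step 15
Reactants: 19 C6 S-ethyl thioester (O5 PMB)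
Product: 20 C6 S-ethyl thioester with free C5 hydroxyl (11-hydroxy analogue of 19)
Conditions: DDQ, CH2Cl2/pH 7 buffer, 0 °C
Reagents that add atoms: none
Why: Oxidative PMB cleavage by DDQ (benzylic hydride abstraction, hydrolysis of the oxocarbenium ion) frees only O5, since silyl ethers, thioester and ester are inert under buffered conditions.

Step 16
Reactants: 20 C6 S-ethyl thioester with free C5 hydroxyl
Product: 21 C6 S-ethyl thioester C5 aldehyde (11-oxo analogue of 19)
Conditions: Dess–Martin periodinane, NaHCO3, CH2Cl2, rt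
Reagents that add atoms: none
Why: Dess–Martin oxidation gives the C5 aldehyde, which has no α-hydrogen and therefore cannot epimerise or enolise in the following steps.

Step 17
Reactants: 21 C6 S-ethyl thioester C5 aldehyde
Product: 22 methyl (3S,4S,5R,6S,10R)-4-[tert-butyl(dimethyl)silyl]oxy-3-formyl-6,10-dimethyl-11-oxo-5,10-bis(triethylsilyloxy)undecanoate (the C5,C6-dialdehyde)
Conditions: Et3SiH, 10% Pd/C, acetone, rt; filtered and used crude
Reagents that add atoms: none
Why: Fukuyama reduction (insertion of zerovalent palladium into the C–S bond, hydride transfer from the silane) gives the C6 aldehyde under neutral conditions without a C6 alcohol ever forming, so the C12 ester cannot lactonise prematurely and C7 is not exposed to base.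

Step 18
Reactants: 22 C5,C6-dialdehyde methyl ester (O4 TES; O8 TBS; O9 TES)
Product: 24 ten-membered (5S,6R)-5-hydroxy-6,12-olide (O4 TES; O8 TBS; O9 TES), via ten-membered 5,6-diol methyl ester 23 (not isolated)
Conditions: SmI2 (5 equiv), THF, rt, slow addition of 22 (final 2 mM), then 12 h; aq. NaHCO3
Reagents that add atoms: none
Why: Two one-electron transfers from divalent samarium turn the C5 and C6 aldehydes into ketyls (or one ketyl adds to the second, samarium-bound carbonyl), and C5–C6 bond formation gives the trivalent-samarium diolate of 23; the closest known reaction type is the SmI2 pinacol cyclisation of alkoxy-substituted dialdehydes, with low-valent titanium pinacol closure as the model for the ten-membered ring size. The carbocycle closes in a 10-exo-trig sense under high dilution, and the lactone then closes by 5-exo-trig acyl substitution of the O6 samarium alkoxide at the C12 methyl ester, O5 being able to reach C12 only through a six-membered ring. C6 should be set by Felkin–Anh addition next to C7 (C8 chain anti to the forming bond, approach past H7, the β-silyl ether exerting little 1,3-induction) and C5 by the polar Felkin–Anh arrangement next to C4 (the non-chelating O4 silyl ether anti to the forming bond, methyl as the small group). Both preferences lead to (5S,6R), which is also the trans diol that pinacol closures of rings of ten or more members generally favour because the two metal-bearing oxygens stay apart. The step needs coupling over simple reduction and cyclisation over oligomerisation, which the aprotic medium, the slow addition and the inertness of ester and silyl ethers to SmI2 in THF should secure; the facial outcome remains the least certain element of the route.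

Step 19
Reactants: 24 ten-membered (5S,6R)-5-hydroxy-6,12-olide
Product: 27 11(13)-methylene lactone with free C5 hydroxyl (O4 TES; O8 TBS; O9 TES), via C11 Mannich base 25 (not isolated), via methiodide 26 (not isolated)
Conditions: LDA (2.5 equiv), THF, −78 °C; CH2=NMe2+ I−, −78 °C → rt; MeI, MeOH, rt; NaHCO3 (aq), CH2Cl2
Reagents that add atoms: N,N-dimethylmethyleneiminium iodide (Eschenmoser's salt) C=[N+](C)C.[I-]
Why: Mannich alkylation of the lactone enolate with Eschenmoser's salt, N-methylation and E1cB loss of trimethylamine install the exocyclic methylene at C11, the C5 hydroxyl travelling as its lithium alkoxide and the C11 configuration of 25 and 26 being erased.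

Step 20
Reactants: 27 11(13)-methylene lactone with free C5 hydroxyl; 28 (R)-2-methylbutanoic acid
Product: 30 C5 (R)-2-methylbutanoate of 27 (O4 TES; O8 TBS; O9 TES), via mixed anhydride 29 (not isolated)
Conditions: 28, 2,4,6-trichlorobenzoyl chloride, Et3N, THF, rt; then 27, DMAP, toluene, rt → 40 °C
Reagents that add atoms: none
Why: Yamaguchi esterification through the mixed anhydride should acylate the hindered secondary C5 hydroxyl under DMAP catalysis without loss of the α-configuration of the acid, all other oxygens being silylated or part of the lactone.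

Step 21
Reactants: 30 C5 (R)-2-methylbutanoate (O4 TES; O8 TBS; O9 TES)
Product: 31 4,9-diol C5 (R)-2-methylbutanoate (O8 TBS)
Conditions: HF·pyridine, pyridine, THF, 0 °C → rt
Reagents that add atoms: none
Why: Buffered fluoride desilylation removes triethylsilyl ethers much faster than the hindered secondary TBS ether, exposing the C9 hydroxyl and the tertiary C4 hydroxyl, which needs no further protection.

Step 22
Reactants: 31 4,9-diol C5 (R)-2-methylbutanoate (O8 TBS)
Product: 32 C9 ketone (O8 TBS; free tertiary C4 hydroxyl)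
Conditions: Dess–Martin periodinane, NaHCO3, CH2Cl2, rt
Reagents that add atoms: none
Why: Dess–Martin oxidation of the only secondary hydroxyl gives the C9 ketone under non-basic conditions, so C8 and C10 are not epimerised and the tertiary C4 hydroxyl is untouched.

Step 23
Reactants: 32 C9 ketone (O8 TBS)
Product: 33 CNP0339940.1
Conditions: HF·pyridine, THF, rt
Reagents that add atoms: none
Why: Acidic fluoride desilylation removes the last silyl group without base, which the α-ketol, the side-chain ester and the methylene lactone would not tolerate.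

**Compound list**

1 | (S)-citronellal, (3S)-3,7-dimethyloct-6-enal | O=CC[C@@H](C)CCC=C(C)C | starting material
2 | (2R,3S)-3,7-dimethyl-2-[(phenylamino)oxy]oct-6-enal (not isolated) | O=C[C@H](ONc1ccccc1)[C@@H](C)CCC=C(C)C | intermediate
3 | (2R,3S)-3,7-dimethyl-2-[(phenylamino)oxy]oct-6-en-1-ol | OC[C@H](ONc1ccccc1)[C@@H](C)CCC=C(C)C | intermediate
4 | (2R,3S)-3,7-dimethyloct-6-ene-1,2-diol | OC[C@H](O)[C@@H](C)CCC=C(C)C | intermediate
5 | (4R)-2,2-dimethyl-4-[(2S)-6-methylhept-5-en-2-yl]-1,3-dioxolane | CC1(C)OC[C@H](O1)[C@@H](C)CCC=C(C)C | intermediate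
6 | (2E,6S)-6-[(4R)-2,2-dimethyl-1,3-dioxolan-4-yl]-2-methylhept-2-en-1-ol | CC1(C)OC[C@H](O1)[C@@H](C)CC/C=C(\C)CO | intermediate
7 | [(2S,3S)-3-{(3S)-3-[(4R)-2,2-dimethyl-1,3-dioxolan-4-yl]butyl}-2-methyloxiran-2-yl]methanol | CC1(C)OC[C@H](O1)[C@@H](C)CC[C@@H]2O[C@@]2(C)CO | intermediate
8 | (4R)-4-[(2S)-4-{(2S,3S)-3-[(4-methoxybenzyl)oxymethyl]-3-methyloxiran-2-yl}butan-2-yl]-2,2-dimethyl-1,3-dioxolane | CC1(C)OC[C@H](O1)[C@@H](C)CC[C@@H]2O[C@@]2(C)COCc1ccc(OC)cc1 | intermediate
9 | (2R,6S)-6-[(4R)-2,2-dimethyl-1,3-dioxolan-4-yl]-1-[(4-methoxybenzyl)oxy]-2-methylheptan-2-ol | CC1(C)OC[C@H](O1)[C@@H](C)CCC[C@@](C)(O)COCc1ccc(OC)cc1 | intermediate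
10 | (2R,3S,7R)-8-[(4-methoxybenzyl)oxy]-3,7-dimethyloctane-1,2,7-triol | OC[C@H](O)[C@@H](C)CCC[C@@](C)(O)COCc1ccc(OC)cc1 | intermediate
11 | (2R,3S,7R)-8-[(4-methoxybenzyl)oxy]-3,7-dimethyl-1,2,7-tris(triethylsilyloxy)octane | CC[Si](CC)(CC)OC[C@H](O[Si](CC)(CC)CC)[C@@H](C)CCC[C@@](C)(O[Si](CC)(CC)CC)COCc1ccc(OC)cc1 | intermediate
12 | (2R,3S,7R)-8-[(4-methoxybenzyl)oxy]-3,7-dimethyl-2,7-bis(triethylsilyloxy)octanal | O=C[C@H](O[Si](CC)(CC)CC)[C@@H](C)CCC[C@@](C)(O[Si](CC)(CC)CC)COCc1ccc(OC)cc1 | intermediate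
13 | (S)-4-benzyloxazolidin-2-one | O=C1N[C@@H](Cc2ccccc2)CO1 | starting material
14 | methyl 4-chloro-4-oxobutanoate (acid chloride of monomethyl succinate) | COC(=O)CCC(Cl)=O | starting material
15 | methyl 4-[(4S)-4-benzyl-2-oxooxazolidin-3-yl]-4-oxobutanoate | COC(=O)CCC(=O)N1[C@@H](Cc2ccccc2)COC1=O | intermediate
16 | Z-dibutylboron enolate of 15 (not isolated) | CCCCB(CCCC)O/C(=C\CC(=O)OC)N1[C@@H](Cc2ccccc2)COC1=O | intermediate
17 | syn-aldol adduct, methyl (3S,4S,5R,6S,10R)-3-{[(4S)-4-benzyl-2-oxooxazolidin-3-yl]carbonyl}-4-hydroxy-11-[(4-methoxybenzyl)oxy]-6,10-dimethyl-5,10-bis(triethylsilyloxy)undecanoate | O=C1OC[C@H](Cc2ccccc2)N1C(=O)[C@@H](CC(=O)OC)[C@H](O)[C@H](O[Si](CC)(CC)CC)[C@@H](C)CCC[C@@](C)(O[Si](CC)(CC)CC)COCc1ccc(OC)cc1 | intermediate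
18 | O8 TBS ether of 17 (4-[tert-butyl(dimethyl)silyl]oxy analogue) | O=C1OC[C@H](Cc2ccccc2)N1C(=O)[C@@H](CC(=O)OC)[C@H](O[Si](C)(C)C(C)(C)C)[C@H](O[Si](CC)(CC)CC)[C@@H](C)CCC[C@@](C)(O[Si](CC)(CC)CC)COCc1ccc(OC)cc1 | intermediate
19 | methyl (3S,4S,5R,6S,10R)-4-[tert-butyl(dimethyl)silyl]oxy-3-[(ethylsulfanyl)carbonyl]-11-[(4-methoxybenzyl)oxy]-6,10-dimethyl-5,10-bis(triethylsilyloxy)undecanoate | CCSC(=O)[C@@H](CC(=O)OC)[C@H](O[Si](C)(C)C(C)(C)C)[C@H](O[Si](CC)(CC)CC)[C@@H](C)CCC[C@@](C)(O[Si](CC)(CC)CC)COCc1ccc(OC)cc1 | intermediate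
20 | 11-hydroxy analogue of 19 (free C5 hydroxyl) | CCSC(=O)[C@@H](CC(=O)OC)[C@H](O[Si](C)(C)C(C)(C)C)[C@H](O[Si](CC)(CC)CC)[C@@H](C)CCC[C@@](C)(O[Si](CC)(CC)CC)CO | intermediate
21 | 11-oxo analogue of 19 (C5 aldehyde, C6 thioester) | CCSC(=O)[C@@H](CC(=O)OC)[C@H](O[Si](C)(C)C(C)(C)C)[C@H](O[Si](CC)(CC)CC)[C@@H](C)CCC[C@@](C)(O[Si](CC)(CC)CC)C=O | intermediate
22 | methyl (3S,4S,5R,6S,10R)-4-[tert-butyl(dimethyl)silyl]oxy-3-formyl-6,10-dimethyl-11-oxo-5,10-bis(triethylsilyloxy)undecanoate (C5,C6-dialdehyde; key-step precursor) | O=C[C@@H](CC(=O)OC)[C@H](O[Si](C)(C)C(C)(C)C)[C@H](O[Si](CC)(CC)CC)[C@@H](C)CCC[C@@](C)(O[Si](CC)(CC)CC)C=O | intermediate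
23 | ten-membered (5S,6R)-5,6-diol with C11–C12 methyl ester side chain on C7 (O4 TES, O8 TBS, O9 TES; formed as its samarium diolate, not isolated) | COC(=O)C[C@@H]1[C@@H](O)[C@H](O)[C@](C)(O[Si](CC)(CC)CC)CCC[C@H](C)[C@@H](O[Si](CC)(CC)CC)[C@H]1O[Si](C)(C)C(C)(C)C | intermediate
24 | ten-membered (5S,6R)-5-hydroxy-6,12-olide (O4 TES, O8 TBS, O9 TES; key-step product) | C1C(=O)O[C@@H]2[C@@H]1[C@H](O[Si](C)(C)C(C)(C)C)[C@H](O[Si](CC)(CC)CC)[C@@H](C)CCC[C@@](C)(O[Si](CC)(CC)CC)[C@H]2O | intermediate
25 | C11 dimethylaminomethyl lactone (Mannich base, CH2NMe2 trans to C8 expected; not isolated) | CN(C)C[C@H]1C(=O)O[C@@H]2[C@@H]1[C@H](O[Si](C)(C)C(C)(C)C)[C@H](O[Si](CC)(CC)CC)[C@@H](C)CCC[C@@](C)(O[Si](CC)(CC)CC)[C@H]2O | intermediate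
26 | trimethylammonium iodide of 25 (not isolated) | C[N+](C)(C)C[C@H]1C(=O)O[C@@H]2[C@@H]1[C@H](O[Si](C)(C)C(C)(C)C)[C@H](O[Si](CC)(CC)CC)[C@@H](C)CCC[C@@](C)(O[Si](CC)(CC)CC)[C@H]2O.[I-] | intermediate
27 | 11(13)-methylene-6,12-olide with free C5 hydroxyl (O4 TES, O8 TBS, O9 TES) | C=C1C(=O)O[C@@H]2[C@@H]1[C@H](O[Si](C)(C)C(C)(C)C)[C@H](O[Si](CC)(CC)CC)[C@@H](C)CCC[C@@](C)(O[Si](CC)(CC)CC)[C@H]2O | intermediate
28 | (R)-2-methylbutanoic acid | CC[C@@H](C)C(=O)O | starting material
29 | (R)-2-methylbutanoic 2,4,6-trichlorobenzoic anhydride (not isolated) | CC[C@@H](C)C(=O)OC(=O)c1c(Cl)cc(Cl)cc1Cl | intermediate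
30 | C5 (R)-2-methylbutanoate of 27 (O4 TES, O8 TBS, O9 TES) | C=C1C(=O)O[C@@H]2[C@@H]1[C@H](O[Si](C)(C)C(C)(C)C)[C@H](O[Si](CC)(CC)CC)[C@@H](C)CCC[C@@](C)(O[Si](CC)(CC)CC)[C@H]2OC(=O)[C@H](C)CC | intermediate
31 | 4,9-diol C5 (R)-2-methylbutanoate (O8 TBS) | C=C1C(=O)O[C@@H]2[C@@H]1[C@H](O[Si](C)(C)C(C)(C)C)[C@H](O)[C@@H](C)CCC[C@@](C)(O)[C@H]2OC(=O)[C@H](C)CC | intermediate
32 | C9 ketone (O8 TBS, free C4 hydroxyl) | C=C1C(=O)O[C@@H]2[C@@H]1[C@H](O[Si](C)(C)C(C)(C)C)C(=O)[C@@H](C)CCC[C@@](C)(O)[C@H]2OC(=O)[C@H](C)CC | intermediate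
33 | CNP0339940.1, (3aS,4S,6S,10R,11S,11aR)-4,10-dihydroxy-6,10-dimethyl-3-methylidene-2,5-dioxododecahydrocyclodeca[b]furan-11-yl (2R)-2-methylbutanoate | C=C1C(=O)O[C@@H]2[C@@H]1[C@H](O)C(=O)[C@@H](C)CCC[C@@](C)(O)[C@H]2OC(=O)[C@H](C)CC | target

**Step count and risks**

Total: 23 steps. Longest linear sequence: 22 steps (steps 1–10 and 12–23, from (S)-citronellal).

Step 18 (SmI2 ring closure). The ketyls may be reduced or couple between molecules instead of closing the ring. The C5 ketyl may lose the C4 silyloxy group by further reduction and β-elimination. The two carbonyl faces may combine to the cis diol or the other trans diol, and lactonisation may stop at the hydroxy ester (then finished with catalytic acid).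

Step 12 (aldol with the ester-bearing imide). The new C8 hydroxyl (or its boron aldolate) may cyclise onto the C12 methyl ester before silylation, and coordination or enolisation through the ester may erode the syn selectivity.
Fallback: C11–C12 is carried as an allyl group. Setting out from 13 and 12, acylation of 13 with pent-4-enoyl chloride gives (S)-4-benzyl-3-(pent-4-enoyl)oxazolidin-2-one F1. The same boron aldol with 12 gives the C7-allyl syn-aldol adduct F2, and TBSOTf gives its O8 TBS ether F3. OsO4 (cat.)/NaIO4/2,6-lutidine cleaves the terminal alkene to the C12 aldehyde F4, NaClO2/NaH2PO4/2-methylbut-2-ene gives the C12 carboxylic acid F5, and TMSCHN2 gives the methyl ester, which is compound 18.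

Step 20 (acylation of the C5 hydroxyl). Acylation of the hindered C5 hydroxyl beside the quaternary C4 may be slow. Under forcing basic conditions O5 may add to the methylene lactone, or the α-centre of the acyl group may epimerise.
Fallback: the order is reversed so that no Michael acceptor is present during acylation. Setting out from hydroxy lactone 24, the lithium alkoxide (LiHMDS, THF, −78 °C) is acylated with mixed anhydride 29 to the O5 (R)-2-methylbutanoate of the saturated lactone F6. Kinetic enolisation of the lactone CH2 with one equivalent of LiHMDS and Eschenmoser's salt then gives the Mannich base F7. MeI gives the methiodide F8, and NaHCO3 elimination returns the route at compound 30. The price is exposure of the side-chain ester to amide base.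

Further compounds
F1 | step 12 | (S)-4-benzyl-3-(pent-4-enoyl)oxazolidin-2-one | C=CCCC(=O)N1[C@@H](Cc2ccccc2)COC1=O
F2 | step 12 | C7-allyl syn-aldol adduct (8-OH, O9 TES, O4 TES, O5 PMB) | O=C1OC[C@H](Cc2ccccc2)N1C(=O)[C@@H](CC=C)[C@H](O)[C@H](O[Si](CC)(CC)CC)[C@@H](C)CCC[C@@](C)(O[Si](CC)(CC)CC)COCc1ccc(OC)cc1
F3 | step 12 | O8 TBS ether of F2 | O=C1OC[C@H](Cc2ccccc2)N1C(=O)[C@@H](CC=C)[C@H](O[Si](C)(C)C(C)(C)C)[C@H](O[Si](CC)(CC)CC)[C@@H](C)CCC[C@@](C)(O[Si](CC)(CC)CC)COCc1ccc(OC)cc1
F4 | step 12 | C12 aldehyde from F3 | O=C1OC[C@H](Cc2ccccc2)N1C(=O)[C@@H](CC=O)[C@H](O[Si](C)(C)C(C)(C)C)[C@H](O[Si](CC)(CC)CC)[C@@H](C)CCC[C@@](C)(O[Si](CC)(CC)CC)COCc1ccc(OC)cc1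
F5 | step 12 | C12 carboxylic acid from F4 | O=C1OC[C@H](Cc2ccccc2)N1C(=O)[C@@H](CC(=O)O)[C@H](O[Si](C)(C)C(C)(C)C)[C@H](O[Si](CC)(CC)CC)[C@@H](C)CCC[C@@](C)(O[Si](CC)(CC)CC)COCc1ccc(OC)cc1
F6 | step 20 | O5 (R)-2-methylbutanoate of saturated lactone 24 | C1C(=O)O[C@@H]2[C@@H]1[C@H](O[Si](C)(C)C(C)(C)C)[C@H](O[Si](CC)(CC)CC)[C@@H](C)CCC[C@@](C)(O[Si](CC)(CC)CC)[C@H]2OC(=O)[C@H](C)CC
F7 | step 20 | C11 dimethylaminomethyl derivative of F6 (Mannich base) | CN(C)C[C@H]1C(=O)O[C@@H]2[C@@H]1[C@H](O[Si](C)(C)C(C)(C)C)[C@H](O[Si](CC)(CC)CC)[C@@H](C)CCC[C@@](C)(O[Si](CC)(CC)CC)[C@H]2OC(=O)[C@H](C)CC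
F8 | step 20 | trimethylammonium iodide of F7 | C[N+](C)(C)C[C@H]1C(=O)O[C@@H]2[C@@H]1[C@H](O[Si](C)(C)C(C)(C)C)[C@H](O[Si](CC)(CC)CC)[C@@H](C)CCC[C@@](C)(O[Si](CC)(CC)CC)[C@H]2OC(=O)[C@H](C)CC.[I-]
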